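**Retrosynthetic overview**
1. Target 24 ⇐ hydrolysis of imide/methyl ester 22 ⇐ reagent-controlled epoxidation of the (4Z)-olefin of 21; the oxirane is the only ring of the target and is made last.
2. C12–C13 by an Evans syn aldol of aldehyde 14 with a 3-silyloxypropanoyl oxazolidinone; C2=C3 by Horner–Wadsworth–Emmons olefination of methyl ketone 12.
3. Z-enone 12 (C3–C12, carrying C7) ⇐ radical scission of the C1–C6 ring bond of cyclohexenol 9; the ring olefin becomes the (4Z)-olefin.
4. 9 ⇐ α′-alkylation and MeLi addition on (S)-3,5-dimethylcyclohexenone 5 ⇐ one-pot enantioselective desymmetrising dehydrogenation of meso ketone 2 ⇐ hydrogenation of 3,5-dimethylphenol 1.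
5. Ring order: the carbocycle comes from the arene (step 1), is desymmetrised (step 2) and destroyed (step 5); the oxirane is formed in step 10.

Target locants C1–C14 (tetradec-2-enedioic acid numbering) are used throughout.

Assumption: the (R,R)-lithium amide removes the same enantiotopic axial α-proton in 2 as it does in 4-tert-butylcyclohexanone, and the spiro transition-state model holds in step 10; if either sense is reversed, the mirror-image reagent is used.

**Route**

Step 1
Reactants: 1 3,5-dimethylphenol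
Product: 2 cis-3,5-dimethylcyclohexanone (meso)
Conditions: H2 (10 bar), 5% Pd/C, AlCl3 (5 mol %), CH2Cl2, 50 °C; fractional distillation to remove the minor trans isomer
Reagents that add atoms: none
Why: Heterogeneous arene hydrogenation of a phenol stops at the cyclohexanone on Pd, and all-syn hydrogen delivery (also the diequatorial, thermodynamic outcome) gives the meso cis isomer.

Step 2
Reactants: 2 cis-3,5-dimethylcyclohexanone
Product: 5 (S)-3,5-dimethylcyclohex-2-en-1-one, via lithium enolate 3 (not isolated), via α-sulfilimino ketone 4 (not isolated)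
Conditions: lithium (R,R)-bis(1-phenylethyl)amide [from the amine hydrochloride and 2 equiv n-BuLi, so LiCl is present], THF, −78 °C; then N-tert-butylbenzenesulfinimidoyl chloride, −78 °C
Reagents that add atoms: none
Why: Proposed new method: the C2-symmetric lithium amide removes one of the two enantiotopic axial α-protons of meso 2 (chiral-base desymmetrisation), enolate 3 is sulfenylated at carbon anti to the neighbouring methyl, and sulfilimine 4 undergoes syn elimination at −78 °C (Mukaiyama dehydrogenation), which erases C3 and leaves C5 as the (S) centre (future C7); the closest known reactions are chiral lithium amide/silyl enol ether formation on this ketone and dehydrogenation of LiN(iPr)2-derived enolates with the same sulfinimidoyl chloride.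

Step 3
Reactants: 5 (S)-3,5-dimethylcyclohex-2-en-1-one, 6 4-bromo-1,1-dimethoxybutane
Product: 8 (5S,6R)-6-(4,4-dimethoxybutyl)-3,5-dimethylcyclohex-2-en-1-one, via cross-conjugated lithium dienolate 7 (not isolated)
Conditions: LiN(iPr)2, THF, −78 °C; then 6, DMPU, Bu4NI (10 mol %), −78 → 0 °C
Reagents that add atoms: none
Why: Kinetic deprotonation of a 3-substituted cyclohexenone occurs at C6 (α′), and SN2 enolate alkylation takes place anti to the C5 methyl; the C6 configuration is irrelevant because this carbon becomes the C8 methylene.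

Step 4
Reactants: 8 (5S,6R)-6-(4,4-dimethoxybutyl)-3,5-dimethylcyclohex-2-en-1-one
Product: 9 (5S,6R)-6-(4,4-dimethoxybutyl)-1,3,5-trimethylcyclohex-2-en-1-ol (both C1 epimers)
Conditions: MeLi, Et2O, −78 °C; then H2O
Reagents that add atoms: methyllithium [Li]C
Why: 1,2-addition of a hard organolithium to the enone carbonyl installs the future C3 methyl; the new carbinol centre is destroyed in step 5, so its configuration does not matter.

Step 5
Reactants: 9 (5S,6R)-6-(4,4-dimethoxybutyl)-1,3,5-trimethylcyclohex-2-en-1-ol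
Product: 12 (3Z,6R)-11,11-dimethoxy-4,6-dimethylundec-3-en-2-one, via alkoxy radical 10 (not isolated), via secondary alkyl radical 11 (not isolated)
Conditions: [Ir(dF(CF3)ppy)2(5,5′-d(CF3)bpy)]PF6 (2 mol %), 2,4,6-triisopropylbenzenethiol (20 mol %), Bu4P[(MeO)2PO2] (25 mol %), PhCF3, blue LEDs, 25 °C
Reagents that add atoms: none
Why: Proposed new method: proton-coupled electron transfer at the tertiary O–H gives alkoxy radical 10, β-scission cleaves the more substituted C1–C6 bond (secondary radical 11 plus a conjugated enone), and hydrogen-atom transfer from the thiol gives 12 with the Z geometry fixed by the former ring and C7 untouched; the closest known reaction is the photocatalytic ring-opening isomerisation of tertiary cycloalkanols to acyclic ketones.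

Step 6
Reactants: 12 (3Z,6R)-11,11-dimethoxy-4,6-dimethylundec-3-en-2-one
Product: 14 methyl (2E,4Z,7R)-3,5,7-trimethyl-12-oxododeca-2,4-dienoate, via acetal dienoate 13 (not isolated)
Conditions: (MeO)2P(O)CH2CO2Me, NaH, THF, 0 → 50 °C; then 1 M aq HCl, THF, 23 °C; chromatography removes the minor 2Z isomer
Reagents that add atoms: trimethyl phosphonoacetate COC(=O)CP(=O)(OC)OC; water O
Why: Horner–Wadsworth–Emmons olefination of the methyl ketone places the ester anti to the larger alkenyl group (2E), and the acidic work-up hydrolyses the dimethyl acetal to the C12 aldehyde without touching the dienoate.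

Step 7
Reactants: 15 (R)-4-benzyl-1,3-oxazolidin-2-one, 16 3-[(tert-butyldimethylsilyl)oxy]propanoic acid
Product: 18 (4R)-4-benzyl-3-{3-[(tert-butyldimethylsilyl)oxy]propanoyl}-1,3-oxazolidin-2-one, via mixed pivalic anhydride 17 (not isolated)
Conditions: 16, PivCl, Et3N, THF, −20 °C; then 15, LiCl, −20 → 23 °C
Reagents that add atoms: none
Why: N-acylation of the oxazolidinone through the mixed pivalic anhydride (LiCl/Et3N activation); the auxiliary centre is not involved.

Step 8
Reactants: 14 methyl (2E,4Z,7R)-3,5,7-trimethyl-12-oxododeca-2,4-dienoate, 18 (4R)-4-benzyl-3-{3-[(tert-butyldimethylsilyl)oxy]propanoyl}-1,3-oxazolidin-2-one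
Product: 20 methyl (2E,4Z,7R,12S,13R)-13-[(4R)-4-benzyl-2-oxo-1,3-oxazolidine-3-carbonyl]-14-[(tert-butyldimethylsilyl)oxy]-12-hydroxy-3,5,7-trimethyltetradeca-2,4-dienoate, via dibutylboron Z-enolate 19 (not isolated)
Conditions: 18, Bu2BOTf, iPr2NEt, CH2Cl2, 0 °C; then 14, −78 → 0 °C; then pH 7 phosphate buffer, MeOH, 30% H2O2, 0 °C
Reagents that add atoms: none
Why: Evans syn aldol through the Z-boron enolate and a closed Zimmerman–Traxler transition state; the (R)-benzyl auxiliary shields one enolate face and sets 12S and 13R together, the aldehyde reacting in preference to the ester.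

Step 9
Reactants: 20 silyl-protected aldol adduct
Product: 21 methyl (2E,4Z,7R,12S,13R)-13-[(4R)-4-benzyl-2-oxo-1,3-oxazolidine-3-carbonyl]-12,14-dihydroxy-3,5,7-trimethyltetradeca-2,4-dienoate
Conditions: HF·pyridine, pyridine, THF, 0 → 23 °C
Reagents that add atoms: none
Why: Fluoride-driven cleavage of the primary silyl ether, done before the acid-sensitive epoxide exists; no stereocentre is affected.

Step 10
Reactants: 21 diol dienoate
Product: 22 methyl (2E,4S,5R,7R,12S,13R)-13-[(4R)-4-benzyl-2-oxo-1,3-oxazolidine-3-carbonyl]-4,5-epoxy-12,14-dihydroxy-3,5,7-trimethyltetradec-2-enoate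
Conditions: L-fructose-derived Shi ketone (30 mol %), KHSO5 (Oxone), K2CO3, Bu4NHSO4 (cat.), MeCN/CH2(OMe)2, aq Na2B4O7/Na2EDTA buffer (pH 10.5), 0 °C
Reagents that add atoms: potassium peroxymonosulfate [K+].[O-]S(=O)(=O)OO
Why: Shi asymmetric epoxidation: the electrophilic chiral dioxirane attacks the electron-richer distal C4=C5 olefin rather than the enoate, concerted oxygen transfer keeps the cis relationship of C3 and C6, and the spiro transition state with this catalyst enantiomer delivers oxygen to the face that gives 4S,5R.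

Step 11
Reactants: 22 epoxy imide methyl ester
Product: 24 (2E,4S,5R,7R,12S,13R)-4,5-epoxy-12-hydroxy-13-(hydroxymethyl)-3,5,7-trimethyltetradec-2-enedioic acid, via lithium carboxylate monoester 23 (not isolated)
Conditions: LiOH, 30% H2O2, THF/H2O, 0 °C; Na2SO3; then LiOH, MeOH/H2O, 23 °C; 1 M HCl to pH 4 at 0 °C, reversed-phase HPLC
Reagents that add atoms: hydrogen peroxide OO; lithium hydroxide [Li+].[OH-]
Why: Hydroperoxide cleaves the imide exocyclically (sulfite reduces the peroxy species) and hydroxide then saponifies the methyl ester; the trisubstituted epoxide and all stereocentres are stable to these basic conditions.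

**Compound list**
1 | 3,5-dimethylphenol | Cc1cc(C)cc(O)c1 | starting material
2 | cis-3,5-dimethylcyclohexanone, (3R,5S), meso | O=C1C[C@H](C)C[C@H](C)C1 | intermediate
3 | lithium (3R,5S)-3,5-dimethylcyclohex-1-en-1-olate | [Li]OC1=C[C@H](C)C[C@H](C)C1 | intermediate
4 | (2S,3R,5S)-2-(N-tert-butyl-S-phenylsulfinimidoyl)-3,5-dimethylcyclohexan-1-one | O=C1[C@@H](S(=NC(C)(C)C)c2ccccc2)[C@H](C)C[C@H](C)C1 | intermediate
5 | (S)-3,5-dimethylcyclohex-2-en-1-one | O=C1C=C(C)C[C@H](C)C1 | intermediate
6 | 4-bromo-1,1-dimethoxybutane | COC(OC)CCCBr | starting material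
7 | lithium (6S)-4,6-dimethylcyclohexa-1,3-dien-2-olate | [Li]OC1=C[C@@H](C)CC(C)=C1 | intermediate
8 | (5S,6R)-6-(4,4-dimethoxybutyl)-3,5-dimethylcyclohex-2-en-1-one | O=C1C=C(C)C[C@H](C)[C@H]1CCCC(OC)OC | intermediate
9 | (5S,6R)-6-(4,4-dimethoxybutyl)-1,3,5-trimethylcyclohex-2-en-1-ol (C1 epimers) | CC1(O)C=C(C)C[C@H](C)[C@H]1CCCC(OC)OC | intermediate
10 | alkoxy radical of 9 | CC1([O])C=C(C)C[C@H](C)[C@H]1CCCC(OC)OC | intermediate
11 | (3Z,6R)-11,11-dimethoxy-4,6-dimethyl-2-oxoundec-3-en-7-yl radical | CC(=O)/C=C(/C)C[C@H](C)[CH]CCCC(OC)OC | intermediate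
12 | (3Z,6R)-11,11-dimethoxy-4,6-dimethylundec-3-en-2-one | CC(=O)/C=C(/C)C[C@H](C)CCCCC(OC)OC | intermediate
13 | methyl (2E,4Z,7R)-12,12-dimethoxy-3,5,7-trimethyldodeca-2,4-dienoate | COC(=O)/C=C(\C)/C=C(/C)C[C@H](C)CCCCC(OC)OC | intermediate
14 | methyl (2E,4Z,7R)-3,5,7-trimethyl-12-oxododeca-2,4-dienoate | COC(=O)/C=C(\C)/C=C(/C)C[C@H](C)CCCCC=O | intermediate
15 | (R)-4-benzyl-1,3-oxazolidin-2-one | O=C1N[C@H](Cc2ccccc2)CO1 | starting material
16 | 3-[(tert-butyldimethylsilyl)oxy]propanoic acid | OC(=O)CCO[Si](C)(C)C(C)(C)C | starting material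
17 | 3-[(tert-butyldimethylsilyl)oxy]propanoic pivalic anhydride | CC(C)(C)C(=O)OC(=O)CCO[Si](C)(C)C(C)(C)C | intermediate
18 | (4R)-4-benzyl-3-{3-[(tert-butyldimethylsilyl)oxy]propanoyl}-1,3-oxazolidin-2-one | O=C1OC[C@@H](Cc2ccccc2)N1C(=O)CCO[Si](C)(C)C(C)(C)C | intermediate
19 | dibutylboron (Z)-enolate of 18 | O=C1OC[C@@H](Cc2ccccc2)N1/C(=C/CO[Si](C)(C)C(C)(C)C)OB(CCCC)CCCC | intermediate
20 | methyl (2E,4Z,7R,12S,13R)-13-[(4R)-4-benzyl-2-oxo-1,3-oxazolidine-3-carbonyl]-14-[(tert-butyldimethylsilyl)oxy]-12-hydroxy-3,5,7-trimethyltetradeca-2,4-dienoate | COC(=O)/C=C(\C)/C=C(/C)C[C@H](C)CCCC[C@H](O)[C@@H](CO[Si](C)(C)C(C)(C)C)C(=O)N1[C@H](Cc2ccccc2)COC1=O | intermediate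
21 | methyl (2E,4Z,7R,12S,13R)-13-[(4R)-4-benzyl-2-oxo-1,3-oxazolidine-3-carbonyl]-12,14-dihydroxy-3,5,7-trimethyltetradeca-2,4-dienoate | COC(=O)/C=C(\C)/C=C(/C)C[C@H](C)CCCC[C@H](O)[C@@H](CO)C(=O)N1[C@H](Cc2ccccc2)COC1=O | intermediate
22 | methyl (2E,4S,5R,7R,12S,13R)-13-[(4R)-4-benzyl-2-oxo-1,3-oxazolidine-3-carbonyl]-4,5-epoxy-12,14-dihydroxy-3,5,7-trimethyltetradec-2-enoate | COC(=O)/C=C(\C)[C@@H]1O[C@]1(C)C[C@H](C)CCCC[C@H](O)[C@@H](CO)C(=O)N1[C@H](Cc2ccccc2)COC1=O | intermediate
23 | lithium (2R,3S,8R,10R,11S,12E)-10,11-epoxy-3-hydroxy-2-(hydroxymethyl)-14-methoxy-8,10,12-trimethyl-14-oxotetradec-12-enoate (C14 carboxylate, C1 methyl ester in target numbering) | COC(=O)/C=C(\C)[C@@H]1O[C@]1(C)C[C@H](C)CCCC[C@H](O)[C@@H](CO)C(=O)O[Li] | intermediate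
24 | (2E,4S,5R,7R,12S,13R)-4,5-epoxy-12-hydroxy-13-(hydroxymethyl)-3,5,7-trimethyltetradec-2-enedioic acid | C/C(=C\C(=O)O)[C@@H]1O[C@]1(C)C[C@H](C)CCCC[C@H](O)[C@@H](CO)C(=O)O | target

**Step count and risks**
Total: 11 steps. Longest linear sequence: 10 steps (1–6, 8–11); step 7 is a one-step side branch.

Steps most likely to fail:

- **Step 5 (ring scission).** The alkoxy radical may return to 9 by back hydrogen transfer faster than it fragments, or the Z-enone may isomerise. Fallback, from 9 back to 12: stoichiometric hypoiodite fragmentation (PhI(OAc)2, I2, NaHCO3, cyclohexane, visible light, 20 °C) traps the ring-opened radical as the iodo enone (3Z,6S)-7-iodo-11,11-dimethoxy-4,6-dimethylundec-3-en-2-one F2. Radical deiodination (Bu3SnH, Et3B/air, toluene, 0 °C) then returns to 12.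

- **Step 2 (one-pot desymmetrising dehydrogenation).** External quench with the sulfur electrophile may give a lower ee than the 85–90% typical of this base, and the free amine may consume reagent. Any C7 epimer carried forward must be removed by HPLC of 20 or 24. Fallback, from 2 back to 5: run the chiral-base deprotonation under internal quench with Me3SiCl at −100 °C and isolate the silyl enol ether trimethyl{[(3R,5S)-3,5-dimethylcyclohex-1-en-1-yl]oxy}silane F1. Saegusa–Ito oxidation (Pd(OAc)2, MeCN, 23 °C) then gives 5.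

- **Step 10 (epoxidation).** Facial selectivity on a twisted Z-trisubstituted dienoate is untested, and the imide sees pH 10.5. Fallback, from 20 back to 22: change to metal-oxo transfer on the silyl ether, using the (salen)MnCl catalyst [N,N′-bis(3,5-di-tert-butylsalicylidene)-1,2-cyclohexanediamine ligand, enantiomer chosen on a small scale], NaOCl and 4-phenylpyridine N-oxide in CH2Cl2 at 0 °C. This gives the epoxy silyl ether methyl (2E,4S,5R,7R,12S,13R)-13-[(4R)-4-benzyl-2-oxo-1,3-oxazolidine-3-carbonyl]-14-[(tert-butyldimethylsilyl)oxy]-4,5-epoxy-12-hydroxy-3,5,7-trimethyltetradec-2-enoate F3, which is desilylated with HF·pyridine/pyridine in THF at 0 °C to reach 22.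

**Further compounds**
F1 | step 2 | trimethyl{[(3R,5S)-3,5-dimethylcyclohex-1-en-1-yl]oxy}silane | C[Si](C)(C)OC1=C[C@H](C)C[C@H](C)C1
F2 | step 5 | (3Z,6S)-7-iodo-11,11-dimethoxy-4,6-dimethylundec-3-en-2-one (C7 epimers) | CC(=O)/C=C(/C)C[C@H](C)C(I)CCCC(OC)OC
F3 | step 10 | methyl (2E,4S,5R,7R,12S,13R)-13-[(4R)-4-benzyl-2-oxo-1,3-oxazolidine-3-carbonyl]-14-[(tert-butyldimethylsilyl)oxy]-4,5-epoxy-12-hydroxy-3,5,7-trimethyltetradec-2-enoate | COC(=O)/C=C(\C)[C@@H]1O[C@]1(C)C[C@H](C)CCCC[C@H](O)[C@@H](CO[Si](C)(C)C(C)(C)C)C(=O)N1[C@H](Cc2ccccc2)COC1=O
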